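## The problem

Abruquinone B (17) is an isoflavanquinone: a 6,7,8-trimethoxychroman (ring A fused to the pyran ring C) that carries a 2,3-dimethoxy-1,4-benzoquinone (ring B) at C3. The two halves are joined by the single C3–C1' bond. C3, flanked by the C2 and C4 methylenes, is the only stereocentre, and the SMILES of the target defines it as (S). With no second stereocentre to relay from, its configuration has to come from a reagent or catalyst. In the quinone the C3 hydrogen is allylic to the quinone C=C and vinylogously activated by a carbonyl group, so acid or base can erase it through a quinone methide tautomer. The quinone is also open to nucleophiles and reductants, so it should be unveiled last, from a ring B phenol with a free para position. Five methyl ethers on two electron-rich rings must stay intact, so the one ring B oxygen that becomes a carbonyl must be marked from the start, and ring A (four oxygens) must not be the ring that is oxidised. The enabling feature is that C3 bears exactly one hydrogen. Replacing it by a second CH2OH, the twin of the C2 arm, gives a prochiral quaternary carbon whose two enantiotopic hydroxymethyl groups are told apart when one of them closes O1–C8a onto ring A. The surplus arm is then removed with retention by way of a non-enolisable aldehyde.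

## Retrosynthesis

**17 back to 15.** The C5'=O and C2'=O bonds of the quinone are traced to phenol 16, whose para position (C5') is free, and 16 to its benzyl ether 15. Oxidative demethylation of a fully methylated ring B was set aside because the tetra-oxygenated ring A would be oxidised first. A phenol-specific (Teuber) oxidation touches ring B only. The forward steps must be near-neutral so that C3–H next to the new quinone is not tautomerised.

**15 back to 13.** The C3–H bond is traced to C3–CHO (14) and then to C3–CH2OH (13). This adds a carbon in the retrosynthetic direction, but it makes C3 quaternary and hence configurationally locked. Forward, the arm is oxidised to an aldehyde that cannot enolise or eliminate the ring oxygen, and rhodium-mediated decarbonylation puts hydrogen where the formyl group was, with retention.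

**13 back to 12 (key disconnection).** The O1–C8a aryl ether bond is cut, giving the achiral diol 12 with an aryl iodide on ring A.
- Cutting O1–C2 instead would need a ring A phenol and prior differentiation of the two arms.
- Cutting C4–C4a would need a Friedel–Crafts closure at a hindered position and would not touch the stereochemical problem.
- The O1–C8a cut makes ring closure and stereo-induction one event, and everything before it needs no stereocontrol.

Forward, a chiral copper catalyst must choose one of two enantiotopic CH2OH groups and couple it to a hindered, electron-rich aryl iodide.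

**12 back to 7 and 10.** The two primary alcohols are traced to the diester 11 (hydride reduction). The C3–C4 bond is then cut to the arylmalonate 7 and the benzylic bromide 10. A tertiary malonate anion and a benzylic bromide are well matched for forming a quaternary carbon, and no elimination is possible in either partner.

**10 back to 8.** Bromide 10 comes from alcohol 9, and 9 from commercial 3,4,5-trimethoxybenzyl alcohol 8 by iodination at one of its two equivalent free positions. The whole oxygenation pattern of ring A is bought.

**7 back to 1, 3 and 6.** The malonate C–C bond is cut to the arylacetate 5 and diethyl carbonate 6. Ester 5 is traced through the ketene dithioacetal S-oxide 4 to aldehyde 2 and the one-carbon reagent 3, a two-step homologation that avoids halide and cyanide chemistry. Aldehyde 2 is the benzyl ether of commercial 2-hydroxy-3,4-dimethoxybenzaldehyde 1, in which the oxygen destined to become the C2' carbonyl is already distinguished.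

## Roads not taken

**Alternative 1:** The C3–C1' bond and a temporary C4–O bond are cut together, leading to 6,7,8-trimethoxy-2H-chromene A2 and 2,3-dimethoxy-1,4-benzoquinone A3.
- Forward key step: A3 is activated by TiCl4/Ti(OiPr)4 modified with a TADDOL diol. The chromene attacks through C3 and the benzylic C4 cation is captured by the neighbouring quinone oxygen. This gives the cis-pterocarpan (6aS,11aS)-8-hydroxy-2,3,4,9,10-pentamethoxypterocarpan A1, whose C6a is C3 of the target. Hydrogenolysis of the benzylic C11a–O bond of A1 and oxidation of the hydroquinone ring so released would finish 17.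
- Merits: it is convergent and very short, needs no protecting group, brings ring B in at the right oxidation level and has no decarbonylation.
- Weak points: enantioselection rests on a stoichiometric titanium TADDOLate whose selectivity depends strongly on the substrate. A3 has a second methoxy group, so both carbonyls are vinylogous esters and the chelate is less well defined than with the usual 2-monoalkoxyquinones. The very electron-rich A2 may be oxidised by the quinone or oligomerise under the Lewis acid, and [2+2] and [5+2] adducts compete.
- Comparison: this road is clearly shorter, and if its enantioselectivity held it would be the better synthesis. The chosen plan sets against it a catalytic, ligand-controlled stereo-determining step on a substrate class where that reaction is established. It also offers a quaternary stereocentre that cannot epimerise until the arm is removed, and a stable alcohol (13) at which enantiomeric purity can be measured and raised.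

**Alternative 2:** Ring A is built rather than bought: the C8a–C4a bond, and with it the arene, is traced to a cyclobutenone.
- Forward key step: an alkenyllithium that already contains C3 adds to dimethyl squarate A6 and the alkoxide is methylated. This gives 4-{(1E,4S)-4-[2-(benzyloxy)-3,4-dimethoxyphenyl]-5-[(tert-butyldimethylsilyl)oxy]pent-1-en-1-yl}-2,3,4-trimethoxycyclobut-2-en-1-one A5. Thermolysis opens the four-membered ring to a dienylketene, which closes by 6π electrocyclisation and enolises to the phenol 6-{(2S)-2-[2-(benzyloxy)-3,4-dimethoxyphenyl]-3-[(tert-butyldimethylsilyl)oxy]propyl}-2,3,4-trimethoxyphenol A4. Desilylation and Mitsunobu closure of O1–C2 would give 15.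
- Merits: the four contiguous oxygens are placed without ambiguity, O1 arrives as a free phenol so no hindered aryl halide coupling is needed, and C3 carries hydrogen from the outset.
- Weak points: the arene that is built is the one that 8 offers ready-made. C3 must be set beforehand by a separate, auxiliary-based alkylation and carried through alkenylmetal chemistry. The route is longer and linear.
- Comparison: it is equal or better in avoiding both the decarbonylation and the congested C–O coupling. The chosen plan sets against it a commercial ring A, fewer steps and a catalytic ring closure that is itself the source of chirality.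

**Alternative 3:** The C4–C4a bond is cut.
- Forward key step: the phenol 4-{(2S)-2-[2-(benzyloxy)-3,4-dimethoxyphenyl]-3-hydroxypropyl}-2,3-dimethoxyphenol A9 is dearomatised with PhI(OAc)2 to the spiroether (3S)-3-[2-(benzyloxy)-3,4-dimethoxyphenyl]-6,7-dimethoxy-1-oxaspiro[4.5]deca-6,9-dien-8-one A8. Under BF3·OEt2 the C4 methylene migrates from the spiro carbon to the neighbouring CH carbon while the oxygen stays and stabilises the cation. The five-membered ether becomes the pyran and the arene re-forms as (3S)-3-[2-(benzyloxy)-3,4-dimethoxyphenyl]-7,8-dimethoxychroman-6-ol A7. O-Methylation would give 15.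
- Merits: it converges on 15 without decarbonylation or metal-catalysed C–O coupling, and the migration terminus is unambiguous because only the CH carbon allows rearomatisation.
- Weak points: the key step creates no stereocentre, so C3 has to be installed earlier by other means. The hypervalent iodine oxidant must select the phenol ring although the electron-rich ring B can itself trap the phenoxenium ion. A9, with a differentiated free hydroxyl in a 1,2,3-trioxygenated ring, is not commercial, and an extra methylation is needed.
- Comparison: the length is comparable, and this road is better in that C3 is never quaternised and nothing has to be excised. The chosen plan sets against it that the ring-forming step is also the enantio-determining step and is catalytic, and that all ring A oxygens come from a cheap arene.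

Key step: step 9

Assumption: the sense of induction of the copper–diamine catalyst on 12 cannot be predicted with certainty; the (1R,2R) ligand is written, and its (1S,2S) antipode is used instead if that is the one that delivers (S)-13.

Assumption: 3 and 4 are racemic at sulfur and 4 may be either alkene isomer; both elements are lost in step 3.

## Route

Step 1
Reactants: 1 2-hydroxy-3,4-dimethoxybenzaldehyde
Product: 2 2-(benzyloxy)-3,4-dimethoxybenzaldehyde
Conditions: BnBr, K2CO3, DMF, 60 °C
Reagents that add atoms: benzyl bromide, BrCc1ccccc1
Why: Williamson O-benzylation of the only acidic site, the hydrogen-bonded ortho-hydroxyl; the benzyl ether marks the one ring B oxygen that is later oxidised and withstands every step up to the hydrogenolysis.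

Step 2
Reactants: 2 2-(benzyloxy)-3,4-dimethoxybenzaldehyde; 3 methyl (methylsulfanyl)methyl sulfoxide
Product: 4 2-(benzyloxy)-3,4-dimethoxy-1-[2-(methylsulfinyl)-2-(methylsulfanyl)ethenyl]benzene
Conditions: BnMe3N+ OH− (Triton B, 40% in MeOH), THF, reflux
Reagents that add atoms: none
Why: Knoevenagel-type condensation of the acidic methylene of 3 with the non-enolisable aldehyde, the first stage of the Ogura–Tsuchihashi arylacetic ester synthesis; either alkene isomer serves.

Step 3
Reactants: 4 2-(benzyloxy)-3,4-dimethoxy-1-[2-(methylsulfinyl)-2-(methylsulfanyl)ethenyl]benzene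
Product: 5 ethyl [2-(benzyloxy)-3,4-dimethoxyphenyl]acetate
Conditions: HCl, EtOH, rt
Reagents that add atoms: ethanol, CCO
Why: Acid-promoted ethanolysis of the ketene dithioacetal S-oxide, the second stage of the Ogura–Tsuchihashi synthesis: ethanol adds to the protonated ketene dithioacetal and the two sulfur groups leave together as the disulfide, so the former aldehyde carbon ends as the benzylic CH2; benzyl and methyl ethers tolerate ethanolic HCl at room temperature.

Step 4
Reactants: 5 ethyl [2-(benzyloxy)-3,4-dimethoxyphenyl]acetate; 6 diethyl carbonate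
Product: 7 diethyl 2-[2-(benzyloxy)-3,4-dimethoxyphenyl]propanedioate
Conditions: NaH, 6 in excess, THF, reflux; then aq. HCl
Reagents that add atoms: none
Why: Crossed Claisen condensation (C-ethoxycarbonylation) of the arylacetate enolate; formation of the stabilised sodium malonate drives the equilibrium and the excess of 6 suppresses self-condensation.

Step 5
Reactants: 8 (3,4,5-trimethoxyphenyl)methanol
Product: 9 (2-iodo-3,4,5-trimethoxyphenyl)methanol
Conditions: I2, CF3CO2Ag, CHCl3, 0 °C to rt
Reagents that add atoms: iodine, II
Why: Silver-assisted electrophilic aromatic iodination; the two free ring positions are equivalent and strongly activated, AgI precipitation makes the step irreversible, and the first iodine deactivates the ring against a second.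

Step 6
Reactants: 9 (2-iodo-3,4,5-trimethoxyphenyl)methanol
Product: 10 1-(bromomethyl)-2-iodo-3,4,5-trimethoxybenzene
Conditions: PBr3, CH2Cl2, 0 °C
Reagents that add atoms: phosphorus tribromide, BrP(Br)Br
Why: Conversion of a benzylic alcohol to the bromide by SN2 displacement of its phosphite ester; aryl iodide and methyl ethers are inert at 0 °C.

Step 7
Reactants: 7 diethyl 2-[2-(benzyloxy)-3,4-dimethoxyphenyl]propanedioate; 10 1-(bromomethyl)-2-iodo-3,4,5-trimethoxybenzene
Product: 11 diethyl 2-[2-(benzyloxy)-3,4-dimethoxyphenyl]-2-[(2-iodo-3,4,5-trimethoxyphenyl)methyl]propanedioate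
Conditions: NaH, DMF, 0 °C to rt
Reagents that add atoms: none
Why: Malonic ester alkylation: the tertiary arylmalonate anion displaces the reactive benzylic bromide by SN2, forming C3–C4 and the quaternary carbon; neither partner can eliminate.

Step 8
Reactants: 11 diethyl 2-[2-(benzyloxy)-3,4-dimethoxyphenyl]-2-[(2-iodo-3,4,5-trimethoxyphenyl)methyl]propanedioate
Product: 12 2-[2-(benzyloxy)-3,4-dimethoxyphenyl]-2-[(2-iodo-3,4,5-trimethoxyphenyl)methyl]propane-1,3-diol
Conditions: LiAlH4, THF, 0 °C; then H2O, aq. NaOH
Reagents that add atoms: none
Why: Hydride reduction of both esters to the prochiral 2,2-disubstituted propane-1,3-diol; the low temperature and short contact time spare the aryl iodide and limit retro-aldol loss of formaldehyde from the half-reduced intermediate.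

Step 9
Reactants: 12 2-[2-(benzyloxy)-3,4-dimethoxyphenyl]-2-[(2-iodo-3,4,5-trimethoxyphenyl)methyl]propane-1,3-diol
Product: 13 {(3S)-3-[2-(benzyloxy)-3,4-dimethoxyphenyl]-6,7,8-trimethoxy-3,4-dihydro-2H-chromen-3-yl}methanol
Conditions: CuI (10 mol %), (1R,2R)-N,N'-dimethyl-1,2-diphenylethane-1,2-diamine (20 mol %), Cs2CO3 (2 equiv), MeCN, 25–40 °C, Ar
Reagents that add atoms: none
Why: Enantioselective intramolecular Ullmann-type C–O coupling that desymmetrises the diol. The diamine-bound monovalent copper, with Cs2CO3, forms a copper alkoxide from one hydroxymethyl group, the aryl–iodine bond adds oxidatively to give a seven-membered aryl copper alkoxide of trivalent copper, and C–O reductive elimination forms O1–C8a. The closest known reaction type is the copper-catalysed enantioselective intramolecular O-arylation of 2-substituted 2-(2-iodobenzyl)propane-1,3-diols to 3,3-disubstituted chromans, a class to which 12 belongs. The pyran ring closes in a 6-exo mode at the sp2 carbon C8a (the breaking C–I bond lies outside the new ring), helped by the gem-disubstitution at the quaternary carbon. The new stereocentre C3 is controlled solely by the chiral diamine on copper, which selects between the two enantiotopic CH2OH groups through diastereomeric cupracycles; the substrate has no stereocentre of its own. The step needs enantiotopic-group selectivity and preference for cyclisation over intermolecular etherification and protodeiodination; the large difference between the ortho-benzyloxyaryl group and the benzylic methylene at the prochiral carbon, the intramolecular setting and the single aryl iodide (the second hydroxyl has nothing left to couple with) secure them. The methoxy group ortho to iodine and the electron-rich ring slow oxidative addition, which is why the iodide, a raised ligand loading and mild warming are chosen.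

Step 10
Reactants: 13 {(3S)-3-[2-(benzyloxy)-3,4-dimethoxyphenyl]-6,7,8-trimethoxy-3,4-dihydro-2H-chromen-3-yl}methanol
Product: 14 (3R)-3-[2-(benzyloxy)-3,4-dimethoxyphenyl]-6,7,8-trimethoxy-3,4-dihydro-2H-chromene-3-carbaldehyde
Conditions: Dess–Martin periodinane, CH2Cl2, 0 °C to rt
Reagents that add atoms: none
Why: Dess–Martin oxidation of the neopentyl primary alcohol under non-basic conditions; the α-carbon is quaternary, so the aldehyde can neither enolise nor expel the ring oxygen, and the descriptor changes to R only because CHO outranks C2.

Step 11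
Reactants: 14 (3R)-3-[2-(benzyloxy)-3,4-dimethoxyphenyl]-6,7,8-trimethoxy-3,4-dihydro-2H-chromene-3-carbaldehyde
Product: 15 (3S)-3-[2-(benzyloxy)-3,4-dimethoxyphenyl]-6,7,8-trimethoxy-3,4-dihydro-2H-chromene
Conditions: RhCl(PPh3)3 (1.1 equiv), xylene, 130–140 °C, Ar
Reagents that add atoms: none
Why: Tsuji–Wilkinson decarbonylation: the formyl C–H adds oxidatively to monovalent rhodium, the alkyl group migrates from the acyl carbon to rhodium and C–H reductive elimination follows, each with retention at the migrating carbon, so hydrogen takes the place of the formyl group and C3 becomes (S); the complex is used stoichiometrically because RhCl(CO)(PPh3)2 does not turn over at this temperature.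

Step 12
Reactants: 15 (3S)-3-[2-(benzyloxy)-3,4-dimethoxyphenyl]-6,7,8-trimethoxy-3,4-dihydro-2H-chromene
Product: 16 2,3-dimethoxy-6-[(3S)-6,7,8-trimethoxy-3,4-dihydro-2H-chromen-3-yl]phenol
Conditions: H2 (1 atm), 10% Pd/C, EtOAc–EtOH, rt
Reagents that add atoms: none
Why: Hydrogenolysis of the benzyl aryl ether; the chroman C2–O1 bond is not benzylic, aryl–oxygen bonds are inert, C3–H is untouched and nothing else is reducible.

Step 13
Reactants: 16 2,3-dimethoxy-6-[(3S)-6,7,8-trimethoxy-3,4-dihydro-2H-chromen-3-yl]phenol
Product: 17 abruquinone B, 2,3-dimethoxy-5-[(3S)-6,7,8-trimethoxy-3,4-dihydro-2H-chromen-3-yl]cyclohexa-2,5-diene-1,4-dione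
Conditions: (KSO3)2NO (2.5 equiv), KH2PO4 buffer, acetone–H2O, 0 °C to rt
Reagents that add atoms: potassium nitrosodisulfonate, [K+].[K+].[O-]S(=O)(=O)N([O])S(=O)(=O)[O-]
Why: Teuber oxidation: one nitrosodisulfonate radical abstracts the phenolic hydrogen, a second adds at the free para position C5', and loss of the imidodisulfonate gives the para-quinone; only the phenol ring reacts, and the near-neutral buffer keeps C3–H beside the new quinone from tautomerising.

## Compound list

1 | 2-hydroxy-3,4-dimethoxybenzaldehyde | COc1ccc(C=O)c(O)c1OC | starting material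
2 | 2-(benzyloxy)-3,4-dimethoxybenzaldehyde | COc1ccc(C=O)c(OCc2ccccc2)c1OC | intermediate
3 | methyl (methylsulfanyl)methyl sulfoxide (racemic at sulfur) | CSCS(C)=O | starting material
4 | 2-(benzyloxy)-3,4-dimethoxy-1-[2-(methylsulfinyl)-2-(methylsulfanyl)ethenyl]benzene (racemic at sulfur, alkene geometry not fixed) | COc1ccc(C=C(SC)S(C)=O)c(OCc2ccccc2)c1OC | intermediate
5 | ethyl [2-(benzyloxy)-3,4-dimethoxyphenyl]acetate | CCOC(=O)Cc1ccc(OC)c(OC)c1OCc1ccccc1 | intermediate
6 | diethyl carbonate | CCOC(=O)OCC | starting material
7 | diethyl 2-[2-(benzyloxy)-3,4-dimethoxyphenyl]propanedioate | CCOC(=O)C(C(=O)OCC)c1ccc(OC)c(OC)c1OCc1ccccc1 | intermediate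
8 | (3,4,5-trimethoxyphenyl)methanol | COc1cc(CO)cc(OC)c1OC | starting material
9 | (2-iodo-3,4,5-trimethoxyphenyl)methanol | COc1cc(CO)c(I)c(OC)c1OC | intermediate
10 | 1-(bromomethyl)-2-iodo-3,4,5-trimethoxybenzene | COc1cc(CBr)c(I)c(OC)c1OC | intermediate
11 | diethyl 2-[2-(benzyloxy)-3,4-dimethoxyphenyl]-2-[(2-iodo-3,4,5-trimethoxyphenyl)methyl]propanedioate | CCOC(=O)C(Cc1cc(OC)c(OC)c(OC)c1I)(C(=O)OCC)c1ccc(OC)c(OC)c1OCc1ccccc1 | intermediate
12 | 2-[2-(benzyloxy)-3,4-dimethoxyphenyl]-2-[(2-iodo-3,4,5-trimethoxyphenyl)methyl]propane-1,3-diol (achiral, prochiral) | COc1cc(CC(CO)(CO)c2ccc(OC)c(OC)c2OCc2ccccc2)c(I)c(OC)c1OC | intermediate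
13 | {(3S)-3-[2-(benzyloxy)-3,4-dimethoxyphenyl]-6,7,8-trimethoxy-3,4-dihydro-2H-chromen-3-yl}methanol | COc1ccc([C@@]2(CO)COc3c(cc(OC)c(OC)c3OC)C2)c(OCc2ccccc2)c1OC | intermediate
14 | (3R)-3-[2-(benzyloxy)-3,4-dimethoxyphenyl]-6,7,8-trimethoxy-3,4-dihydro-2H-chromene-3-carbaldehyde | COc1ccc([C@@]2(C=O)COc3c(cc(OC)c(OC)c3OC)C2)c(OCc2ccccc2)c1OC | intermediate
15 | (3S)-3-[2-(benzyloxy)-3,4-dimethoxyphenyl]-6,7,8-trimethoxy-3,4-dihydro-2H-chromene | COc1ccc([C@H]2COc3c(cc(OC)c(OC)c3OC)C2)c(OCc2ccccc2)c1OC | intermediate
16 | 2,3-dimethoxy-6-[(3S)-6,7,8-trimethoxy-3,4-dihydro-2H-chromen-3-yl]phenol | COc1ccc([C@H]2COc3c(cc(OC)c(OC)c3OC)C2)c(O)c1OC | intermediate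
17 | abruquinone B, 2,3-dimethoxy-5-[(3S)-6,7,8-trimethoxy-3,4-dihydro-2H-chromen-3-yl]cyclohexa-2,5-diene-1,4-dione | COC1=C(OC)C(=O)C([C@H]2COc3c(cc(OC)c(OC)c3OC)C2)=CC1=O | target

## Step count and least certain steps

Total: 13 steps. Longest linear sequence: 11 steps (steps 1–4 and 7–13); the ring A branch (steps 5 and 6) joins at step 7.

**Step 9 (key step).** The chiral catalyst may discriminate poorly between the two hydroxymethyl arms, because the bulky ortho-benzyloxyaryl group can distort the cupracycle. Oxidative addition into the hindered, electron-rich C–I bond may also be slow enough for protodeiodination or intermolecular etherification to compete.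

Fallback: the arms are distinguished by an enzyme and the ring is then closed without asymmetric induction. It sets out from 12 and returns at 13.
- Lipase-catalysed monoacetylation (Burkholderia cepacia lipase, vinyl acetate, t-BuOMe) should give (2S)-2-[2-(benzyloxy)-3,4-dimethoxyphenyl]-3-hydroxy-2-[(2-iodo-3,4,5-trimethoxyphenyl)methyl]propyl acetate F1; a lipase of the required preference is selected by screening.
- The free hydroxyl is protected under acid catalysis, which avoids acyl migration (3,4-dihydro-2H-pyran, pyridinium p-toluenesulfonate). This gives (2S)-2-[2-(benzyloxy)-3,4-dimethoxyphenyl]-2-[(2-iodo-3,4,5-trimethoxyphenyl)methyl]-3-(tetrahydro-2H-pyran-2-yloxy)propyl acetate F2.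
- Methanolysis (K2CO3, MeOH) frees the other arm as (2R)-2-[2-(benzyloxy)-3,4-dimethoxyphenyl]-2-[(2-iodo-3,4,5-trimethoxyphenyl)methyl]-3-(tetrahydro-2H-pyran-2-yloxy)propan-1-ol F3.
- Ullmann etherification with an achiral catalyst (CuI, 1,10-phenanthroline, Cs2CO3, toluene, 90 °C) closes the ring to 2-({(3R)-3-[2-(benzyloxy)-3,4-dimethoxyphenyl]-6,7,8-trimethoxy-3,4-dihydro-2H-chromen-3-yl}methoxy)tetrahydro-2H-pyran F4.
- Acetal methanolysis (pyridinium p-toluenesulfonate, MeOH) gives 13.

**Step 11.** Extrusion of CO from the hindered acyl rhodium may be slow. The tertiary benzylic alkyl rhodium hydride may undergo β-hydride or β-aryloxide elimination, or Rh–C homolysis, before C–H reductive elimination; these would lead to olefin formation, ring opening or partial loss of configuration.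

Fallback: C3 is reset by asymmetric hydrogenation. It sets out from 14 and returns at 15.
- Pinnick oxidation (NaClO2, NaH2PO4, 2-methylbut-2-ene, t-BuOH–H2O) gives (3R)-3-[2-(benzyloxy)-3,4-dimethoxyphenyl]-6,7,8-trimethoxy-3,4-dihydro-2H-chromene-3-carboxylic acid F5.
- Kochi oxidative decarboxylation (Pb(OAc)4, catalytic Cu(OAc)2, pyridine, benzene, 80 °C) gives the stilbene-type alkene 3-[2-(benzyloxy)-3,4-dimethoxyphenyl]-6,7,8-trimethoxy-2H-chromene F6.
- Iridium-catalysed asymmetric hydrogenation gives 15. The catalyst is [Ir(cod)(L)][B(3,5-(CF3)2C6H3)4], with L a chiral phosphine–oxazoline such as 4-tert-butyl-2-[2-(diphenylphosphanyl)phenyl]-4,5-dihydrooxazole, antipode chosen for (S), under H2 in CH2Cl2.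

**Step 8.** The half-reduced β-alkoxy ester may lose formaldehyde by retro-aldol cleavage, favoured by the aryl group that stabilises the resulting enolate. Hydride may also reduce the C–I bond.

Fallback: the second hydroxymethyl group is introduced by a Tollens condensation instead of a malonate. It sets out from 5 (with 10), returns at 12, and bypasses steps 4, 7 and 8.
- Alkylation of the enolate of 5 (LiN(i-Pr)2, THF, −78 °C) with 10 gives racemic ethyl 2-[2-(benzyloxy)-3,4-dimethoxyphenyl]-3-(2-iodo-3,4,5-trimethoxyphenyl)propanoate F7.
- Partial reduction (i-Bu2AlH, toluene, −78 °C) gives racemic 2-[2-(benzyloxy)-3,4-dimethoxyphenyl]-3-(2-iodo-3,4,5-trimethoxyphenyl)propanal F8.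
- Aqueous formaldehyde with KOH (aldol addition, then crossed Cannizzaro reduction) gives 12.

**Step 13.** The phenoxyl radical may couple or over-oxidise instead of being trapped at C5', and the product may tautomerise at C3 if the medium drifts from neutrality.

Fallback: the para oxygen is introduced first and the hydroquinone is then dehydrogenated under neutral conditions. It sets out from 16 and returns at 17.
- Elbs persulfate oxidation (K2S2O8, aq. NaOH, 0 °C to rt) gives potassium 4-hydroxy-2,3-dimethoxy-5-[(3S)-6,7,8-trimethoxy-3,4-dihydro-2H-chromen-3-yl]phenyl sulfate F9.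
- Acid hydrolysis (aq. HCl, 60 °C) gives 2,3-dimethoxy-5-[(3S)-6,7,8-trimethoxy-3,4-dihydro-2H-chromen-3-yl]benzene-1,4-diol F10.
- Oxidation with Ag2O in Et2O gives 17.

## Further compounds

F1 | step 9 | (2S)-2-[2-(benzyloxy)-3,4-dimethoxyphenyl]-3-hydroxy-2-[(2-iodo-3,4,5-trimethoxyphenyl)methyl]propyl acetate | COc1cc(C[C@](CO)(COC(C)=O)c2ccc(OC)c(OC)c2OCc2ccccc2)c(I)c(OC)c1OC
F2 | step 9 | (2S)-2-[2-(benzyloxy)-3,4-dimethoxyphenyl]-2-[(2-iodo-3,4,5-trimethoxyphenyl)methyl]-3-(tetrahydro-2H-pyran-2-yloxy)propyl acetate (mixture at the acetal carbon) | COc1cc(C[C@](COC2CCCCO2)(COC(C)=O)c2ccc(OC)c(OC)c2OCc2ccccc2)c(I)c(OC)c1OC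
F3 | step 9 | (2R)-2-[2-(benzyloxy)-3,4-dimethoxyphenyl]-2-[(2-iodo-3,4,5-trimethoxyphenyl)methyl]-3-(tetrahydro-2H-pyran-2-yloxy)propan-1-ol (mixture at the acetal carbon) | COc1cc(C[C@](COC2CCCCO2)(CO)c2ccc(OC)c(OC)c2OCc2ccccc2)c(I)c(OC)c1OC
F4 | step 9 | 2-({(3R)-3-[2-(benzyloxy)-3,4-dimethoxyphenyl]-6,7,8-trimethoxy-3,4-dihydro-2H-chromen-3-yl}methoxy)tetrahydro-2H-pyran (mixture at the acetal carbon) | COc1ccc([C@@]2(COC3CCCCO3)COc3c(cc(OC)c(OC)c3OC)C2)c(OCc2ccccc2)c1OC
F5 | step 11 | (3R)-3-[2-(benzyloxy)-3,4-dimethoxyphenyl]-6,7,8-trimethoxy-3,4-dihydro-2H-chromene-3-carboxylic acid | COc1ccc([C@@]2(C(=O)O)COc3c(cc(OC)c(OC)c3OC)C2)c(OCc2ccccc2)c1OC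
F6 | step 11 | 3-[2-(benzyloxy)-3,4-dimethoxyphenyl]-6,7,8-trimethoxy-2H-chromene | COc1ccc(C2=Cc3cc(OC)c(OC)c(OC)c3OC2)c(OCc2ccccc2)c1OC
F7 | step 8 | ethyl 2-[2-(benzyloxy)-3,4-dimethoxyphenyl]-3-(2-iodo-3,4,5-trimethoxyphenyl)propanoate (racemic) | CCOC(=O)C(Cc1cc(OC)c(OC)c(OC)c1I)c1ccc(OC)c(OC)c1OCc1ccccc1
F8 | step 8 | 2-[2-(benzyloxy)-3,4-dimethoxyphenyl]-3-(2-iodo-3,4,5-trimethoxyphenyl)propanal (racemic) | O=CC(Cc1cc(OC)c(OC)c(OC)c1I)c1ccc(OC)c(OC)c1OCc1ccccc1
F9 | step 13 | potassium 4-hydroxy-2,3-dimethoxy-5-[(3S)-6,7,8-trimethoxy-3,4-dihydro-2H-chromen-3-yl]phenyl sulfate | [K+].COc1c(OS(=O)(=O)[O-])cc([C@H]2COc3c(cc(OC)c(OC)c3OC)C2)c(O)c1OC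
F10 | step 13 | 2,3-dimethoxy-5-[(3S)-6,7,8-trimethoxy-3,4-dihydro-2H-chromen-3-yl]benzene-1,4-diol | COc1c(O)cc([C@H]2COc3c(cc(OC)c(OC)c3OC)C2)c(O)c1OC
A1 | alternative 1 | (6aS,11aS)-8-hydroxy-2,3,4,9,10-pentamethoxypterocarpan (cis) | COc1c(O)cc2c(c1OC)O[C@@H]1c3cc(OC)c(OC)c(OC)c3OC[C@H]21
A2 | alternative 1 | 6,7,8-trimethoxy-2H-chromene | COc1cc2C=CCOc2c(OC)c1OC
A3 | alternative 1 | 2,3-dimethoxy-1,4-benzoquinone | COC1=C(OC)C(=O)C=CC1=O
A4 | alternative 2 | 6-{(2S)-2-[2-(benzyloxy)-3,4-dimethoxyphenyl]-3-[(tert-butyldimethylsilyl)oxy]propyl}-2,3,4-trimethoxyphenol | COc1cc(C[C@H](CO[Si](C)(C)C(C)(C)C)c2ccc(OC)c(OC)c2OCc2ccccc2)c(O)c(OC)c1OC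
A5 | alternative 2 | 4-{(1E,4S)-4-[2-(benzyloxy)-3,4-dimethoxyphenyl]-5-[(tert-butyldimethylsilyl)oxy]pent-1-en-1-yl}-2,3,4-trimethoxycyclobut-2-en-1-one (either configuration at the ring carbon) | COC1=C(OC)C(OC)(/C=C/C[C@H](CO[Si](C)(C)C(C)(C)C)c2ccc(OC)c(OC)c2OCc2ccccc2)C1=O
A6 | alternative 2 | dimethyl squarate, 3,4-dimethoxycyclobut-3-ene-1,2-dione | COC1=C(OC)C(=O)C1=O
A7 | alternative 3 | (3S)-3-[2-(benzyloxy)-3,4-dimethoxyphenyl]-7,8-dimethoxychroman-6-ol | COc1ccc([C@H]2COc3c(cc(O)c(OC)c3OC)C2)c(OCc2ccccc2)c1OC
A8 | alternative 3 | (3S)-3-[2-(benzyloxy)-3,4-dimethoxyphenyl]-6,7-dimethoxy-1-oxaspiro[4.5]deca-6,9-dien-8-one (either configuration at the spiro carbon) | COC1=C(OC)C2(C=CC1=O)C[C@H](CO2)c1ccc(OC)c(OC)c1OCc1ccccc1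
A9 | alternative 3 | 4-{(2S)-2-[2-(benzyloxy)-3,4-dimethoxyphenyl]-3-hydroxypropyl}-2,3-dimethoxyphenol | COc1ccc([C@@H](CO)Cc2ccc(O)c(OC)c2OC)c(OCc2ccccc2)c1OC
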